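The ratio 110% in flask north-west is what I watch: the cover, the charge of second nucleophile over the charge of substrate, taking one of each per capture. Time drops out of it.

| setting | red | green | amber | west | south-east | north-west | north |
|---|---|---|---|---|---|---|---|
| substrate | 0.24 M | 0.24 M | 0.24 M | 0.24 M | 0.24 M | 0.24 M | 0.24 M |
| first nucleophile | 0.12 M | 0.12 M | 0.12 M | 0.120 M | 0.120 M | 0.120 M (fed, over 3.0 min) | 0.120 M |
| second nucleophile | 0.264 M | 0.13 M | 0.53 M | 0.264 M (fed, over 3.0 min) | 0.264 M | 0.264 M | 0.264 M (in portions, 3, over 3.0 min) |
| protic impurity | 0.048 M | 0.048 M | 0.048 M | 0.0480 M | 0.0480 M | 0.0480 M | 0.0480 M |
| remark | run made earlier | run made earlier | run made earlier | all else is in the flask from the start; the feed brings no volume worth counting | everything together at the start | all else is in the flask from the start; the feed brings no volume worth counting | first portion at the start, last at 3.0 min |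
| time |  |  |  | 4.0 min | 4.0 min | 4.0 min | 4.0 min |

| run | time / min | target / % | other capture product / % |
|---|---|---|---|
| red | 0.500 | 26.9 | 48.6 |
| red | 1.33 | 21.2 | 58.4 |
| red | 2.50 | 14.9 | 60.8 |
| red | 4.00 | 8.8 | 60.0 |
| green | 0.417 | 36.9 | 29.9 |
| green | 1.00 | 38.8 | 40.1 |
| green | 2.00 | 37.6 | 42.7 |
| green | 3.00 | 36.4 | 44.0 |
| amber | 0.250 | 14.8 | 49.7 |
| amber | 0.667 | 10.6 | 68.5 |
| amber | 1.33 | 5.8 | 71.3 |
| amber | 3.00 | 0 | 72.6 |

(scatter of a reading: 0.5 percentage points)



- which flask leads in share of target in target plus other capture product ("all alike" within 1.5 percentage points) (west / south-east / north-west / north / all alike)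
- share of target in target plus other capture product at the end, west
- share of target in target plus other capture product at the end, south-east
- share of target in target plus other capture product at the end, north-west
- share of target in target plus other capture product at the end, north

1. The runs. In the green run the cover is 54.2%, and other capture product reads 44.0% at 3.00 min, less than that cover, while target reads 36.4%. In the red run the cover is 110%, and target falls from 26.9% to 8.8%. Leftover second nucleophile seems to eat target.

2. First instants of north-west. The first nucleophile enters at 0.0400 M/min, while c(second nucleophile) starts at its full charge. By 0.500 min the feed has brought 8.33% of the substrate charge, far less than the cover. So the second nucleophile leads the capture.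

3. Middle. In the red run, target plus other capture product reads 79.6% by 1.33 min, so I take that as the length of the race. By then the north-west feed has brought 22.2%. The cover is above one, so against the second nucleophile substrate is the limiting reagent, and the second nucleophile can take what the feed does not. My estimate of target made lies between 8.33% and 22.2%.

4. End. If leftover second nucleophile then works on target, as the red run suggests, the low end is the likelier, and I commit to a share near 8.33% for north-west.

The forecast names north as leader, with west 33%, south-east 12.8%, north-west 9% and north 35%. On north-west it reasons: “Feeding the first nucleophile starves it early”.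

The flasks give north as leader, with west 25.4%, south-east 14.2%, north-west 6.52% and north 27.7%. In north-west at 4.00 min, other capture product stands at 87.3%, less than the cover, with substrate at 0%. Target plus over-reaction product comes to 12.7%, more than 8.33% and less than 22.2%.

    second nucleophile + target → over-reaction product (k = 0.0814 /M/s)
    first nucleophile + protic impurity → quenched reagent (k = 0.133 /M/s)
    first nucleophile + intermediate → target (k = 16.3 /M/s)
    substrate ⇌ intermediate (K = 0.0770, k = 0.110 /s)
    second nucleophile + intermediate → other capture product (k = 7.29 /M/s)

In a neighbour of north-west, with 0.16 M of second nucleophile and all else as in north-west, the cover is 66.7%, below one, which leaves 33.3% of the substrate beyond its reach. The computed flask holds 32.9% target, a share of 33.6%.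

Readings and results are simulated on assumed constants, noise included.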